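## Retrosynthetic overview

1. The target comes from one global dealkylation (two tert-butyl ethers, one aryl methyl ether, one methyl ester) of a fully assembled tetralin salicylate.
2. Aromatic ring A is built by a [3+3] Knoevenagel/aldol benzannulation of an α-hydroxymethylene cyclohexanone with methyl 4-methoxyacetoacetate; the ketone comes from the ring alkene by hydroboration/oxidation.
3. Key step: both primary C–O bonds and both side-chain stereocentres come from one ligand-controlled double anti-Markovnikov hydro-tert-butoxylation of a triene (new CuH method).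
4. The triene comes from (R)-limonene (supplies ring B and its side-chain-bearing stereocentre) and 4-bromo-2-methylbut-1-ene by allylic lithiation/alkylation.
5. Ring order: saturated ring B is bought with limonene; aromatic ring A is formed in step 5, after the CH(CH3) centre has been equilibrated to trans.

Assumption: (R)-DTBM-SEGPHOS–CuH is taken to deliver hydride to the alkene face that gives the S configuration at both new centres; if a test run shows the opposite sense, (S)-DTBM-SEGPHOS is used and nothing else changes.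

## Route

Step 1
Reactants: 1 (R)-(+)-limonene; 2 4-bromo-2-methylbut-1-ene
Product: 4 (4R)-1-methyl-4-(6-methylhepta-1,6-dien-2-yl)cyclohex-1-ene, via 10-lithiolimonene 3 (not isolated)
Conditions: 1 (2 equiv), n-BuLi (1.1 equiv), TMEDA (1.1 equiv), hexane, 23 °C, 18 h; then THF, −78 °C, 2 (1.0 equiv), → 0 °C
Reagents that add atoms: none
Why: TMEDA-activated n-BuLi lithiates the isopropenyl methyl group (allylic lithiation, the ring stereocentre is untouched) and the symmetric 2-substituted allyllithium is alkylated by the primary bromide (SN2), either allyl terminus giving the same product.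

Step 2
Reactants: 4 (4R)-1-methyl-4-(6-methylhepta-1,6-dien-2-yl)cyclohex-1-ene
Product: 6 (4R)-4-[(2S,6S)-1,7-di-tert-butoxy-6-methylheptan-2-yl]-1-methylcyclohex-1-ene, via mono-tert-butyl ether 5 (not isolated)
Conditions: Cu(OAc)2 (5 mol%), (R)-DTBM-SEGPHOS (5.5 mol%), (MeO)2MeSiH (6 equiv), tert-butyl perbenzoate (2.6 equiv, syringe pump, 8 h), THF, 40 °C
Reagents that add atoms: tert-butyl perbenzoate, CC(C)(C)OOC(=O)c1ccccc1
Why: Proposed new method: ligand-controlled CuH-catalysed anti-Markovnikov hydro-tert-butoxylation, in which L*CuH hydrocuprates each 1,1-disubstituted alkene with copper on CH2 and face-selective hydride delivery to the internal carbon (this sets both side-chain centres as S with one ligand antipode, because in both alkenes the larger substituent lies on the same side relative to the new CH2O arm; the trisubstituted ring alkene is inert), the primary alkyl monovalent copper is then oxidised at oxygen by the perester (O–O oxidative addition to an alkyl trivalent copper tert-butoxide, then C–O reductive elimination, the stereocentre being β to copper and so unaffected) and the copper benzoate is returned to CuH by the silane; the closest known reaction types are the CuH-catalysed anti-Markovnikov hydroamination of 1,1-disubstituted alkenes with O-benzoyl hydroxylamines and the electrophilic tert-butoxylation of Grignard reagents with tert-butyl perbenzoate.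

Step 3
Reactants: 6 (4R)-4-[(2S,6S)-1,7-di-tert-butoxy-6-methylheptan-2-yl]-1-methylcyclohex-1-ene
Product: 8 (2R,5R)-5-[(2S,6S)-1,7-di-tert-butoxy-6-methylheptan-2-yl]-2-methylcyclohexan-1-one, via alkylborane 7 (not isolated)
Conditions: BH3·THF (1.3 equiv), THF, 0 → 23 °C; then N-methylmorpholine N-oxide (8 equiv), (n-Pr4N)RuO4 (5 mol%), 4 Å MS, CH2Cl2, 23 °C; then NaOMe (0.2 equiv), MeOH, 23 °C
Reagents that add atoms: N-methylmorpholine N-oxide, C[N+]1([O-])CCOCC1
Why: Brown hydroboration puts boron on the less substituted ring carbon, amine-oxide C–B oxidation and Ley–Griffith oxidation give the ketone in one pot, and base equilibration of the epimerisable α-methyl centre gives the diequatorial trans-2,5-disubstituted cyclohexanone (thermodynamic control, about 4:1 or better; the centre is locked only in step 5).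

Step 4
Reactants: 8 (2R,5R)-5-[(2S,6S)-1,7-di-tert-butoxy-6-methylheptan-2-yl]-2-methylcyclohexan-1-one
Product: 9 (2Z,3S,6R)-3-[(2S,6S)-1,7-di-tert-butoxy-6-methylheptan-2-yl]-2-(hydroxymethylidene)-6-methylcyclohexan-1-one
Conditions: NaH (2.5 equiv), HCO2Et (5 equiv), MeOH (cat.), THF, 0 → 23 °C; aq. HCl
Reagents that add atoms: ethyl formate, CCOC=O
Why: Crossed Claisen formylation occurs only at the α-methylene, because acylation at the CH(CH3) side is reversible and cannot give a stabilised enolate.

Step 5
Reactants: 9 (2Z,3S,6R)-3-[(2S,6S)-1,7-di-tert-butoxy-6-methylheptan-2-yl]-2-(hydroxymethylidene)-6-methylcyclohexan-1-one; 10 methyl 4-methoxy-3-oxobutanoate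
Product: 12 methyl (5R,8S)-8-[(2S,6S)-1,7-di-tert-butoxy-6-methylheptan-2-yl]-3-hydroxy-4-methoxy-5-methyl-5,6,7,8-tetrahydronaphthalene-2-carboxylate, via Knoevenagel adduct 11 (not isolated)
Conditions: 10 (1.5 equiv), piperidine (0.3 equiv), AcOH (0.3 equiv), PhMe, 110 °C, Dean–Stark
Reagents that add atoms: none
Why: Amine-catalysed Knoevenagel condensation of the acidic C2 methylene of 10 with the formyl carbon, then intramolecular enamine aldol of the CH2OMe carbon onto the ring ketone, dehydration and tautomerisation give the arene ([3+3] benzannulation of the hydroxymethylene-ketone/β-keto ester type); aromatisation freezes the CH(CH3) centre as the trans isomer, in which both benzylic substituents sit pseudo-axial and avoid peri strain (minor cis epimer removed by chromatography).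

Step 6
Reactants: 12 methyl (5R,8S)-8-[(2S,6S)-1,7-di-tert-butoxy-6-methylheptan-2-yl]-3-hydroxy-4-methoxy-5-methyl-5,6,7,8-tetrahydronaphthalene-2-carboxylate
Product: 13 (5R,8S)-8-[(2S,6S)-1,7-dihydroxy-6-methylheptan-2-yl]-3,4-dihydroxy-5-methyl-5,6,7,8-tetrahydronaphthalene-2-carboxylic acid
Conditions: AlCl3 (12 equiv), EtSH/CH2Cl2 (1:2), 0 → 23 °C, 12 h, Ar; aq. HCl
Reagents that add atoms: none
Why: Hard-acid/soft-nucleophile dealkylation (Node–Fujita type) cleaves the chelated aryl methyl ether and the methyl ester by thiol attack at methyl and both tert-butyl ethers by ionisation, without touching primary alcohols or the benzylic stereocentres.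

## Compound list

1 | (R)-(+)-limonene, (4R)-1-methyl-4-(prop-1-en-2-yl)cyclohex-1-ene | CC1=CC[C@@H](CC1)C(C)=C | starting material
2 | 4-bromo-2-methylbut-1-ene | CC(=C)CCBr | starting material
3 | 10-lithiolimonene, [2-[(1R)-4-methylcyclohex-3-en-1-yl]prop-2-en-1-yl]lithium (TMEDA complex) | [Li]CC(=C)[C@@H]1CCC(C)=CC1 | intermediate
4 | (4R)-1-methyl-4-(6-methylhepta-1,6-dien-2-yl)cyclohex-1-ene | C=C(C)CCCC(=C)[C@@H]1CCC(C)=CC1 | intermediate
5 | (4R)-4-[(6S)-7-tert-butoxy-6-methylhept-1-en-2-yl]-1-methylcyclohex-1-ene (the methyl-substituted alkene is assumed to react first) | C[C@H](COC(C)(C)C)CCCC(=C)[C@@H]1CCC(C)=CC1 | intermediate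
6 | (4R)-4-[(2S,6S)-1,7-di-tert-butoxy-6-methylheptan-2-yl]-1-methylcyclohex-1-ene | C[C@H](COC(C)(C)C)CCC[C@H](COC(C)(C)C)[C@@H]1CCC(C)=CC1 | intermediate
7 | [(1R,2R,5R)-5-[(2S,6S)-1,7-di-tert-butoxy-6-methylheptan-2-yl]-2-methylcyclohexyl]borane (boron trans to CH3; drawn as the monoalkylborane; the (1S,2S,5R) ring-face isomer also forms and converges at 8) | C[C@H](COC(C)(C)C)CCC[C@H](COC(C)(C)C)[C@@H]1CC[C@@H](C)[C@H](B)C1 | intermediate
8 | (2R,5R)-5-[(2S,6S)-1,7-di-tert-butoxy-6-methylheptan-2-yl]-2-methylcyclohexan-1-one (trans) | C[C@H](COC(C)(C)C)CCC[C@H](COC(C)(C)C)[C@@H]1CC[C@@H](C)C(=O)C1 | intermediate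
9 | (2Z,3S,6R)-3-[(2S,6S)-1,7-di-tert-butoxy-6-methylheptan-2-yl]-2-(hydroxymethylidene)-6-methylcyclohexan-1-one (chelated enol) | C[C@H](COC(C)(C)C)CCC[C@H](COC(C)(C)C)[C@@H]1CC[C@@H](C)C(=O)/C1=C\O | intermediate
10 | methyl 4-methoxy-3-oxobutanoate (methyl 4-methoxyacetoacetate) | COCC(=O)CC(=O)OC | starting material
11 | methyl 2-{[(3R,6S)-6-[(2S,6S)-1,7-di-tert-butoxy-6-methylheptan-2-yl]-3-methyl-2-oxocyclohexylidene]methyl}-4-methoxy-3-oxobutanoate (tautomeric mixture; alkene geometry and the acidic CH centre not defined) | C[C@H](COC(C)(C)C)CCC[C@H](COC(C)(C)C)[C@@H]1CC[C@@H](C)C(=O)C1=CC(C(=O)OC)C(=O)COC | intermediate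
12 | methyl (5R,8S)-8-[(2S,6S)-1,7-di-tert-butoxy-6-methylheptan-2-yl]-3-hydroxy-4-methoxy-5-methyl-5,6,7,8-tetrahydronaphthalene-2-carboxylate (5-CH3 and 8-side chain trans) | C[C@H](COC(C)(C)C)CCC[C@H](COC(C)(C)C)[C@@H]1CC[C@@H](C)c2c1cc(C(=O)OC)c(O)c2OC | intermediate
13 | (5R,8S)-8-[(2S,6S)-1,7-dihydroxy-6-methylheptan-2-yl]-3,4-dihydroxy-5-methyl-5,6,7,8-tetrahydronaphthalene-2-carboxylic acid (CNP0255074.1) | C[C@H](CO)CCC[C@H](CO)[C@@H]1CC[C@@H](C)c2c1cc(C(=O)O)c(O)c2O | target

## Step count and risks

Total steps: 6. Longest linear sequence: 6 (from limonene 1).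

Steps most likely to fail:

**Step 2 (proposed new step).** The perester may be reduced by CuH before hydrocupration, may oxidise the phosphine, or may give benzoate instead of ether. Facial control at the methyl/primary-alkyl alkene is the weakest point (perhaps about 9:1), and that remote epimer would be hard to remove. The fallback uses known chemistry, sets out from 4 and returns at 6. CuH-catalysed hydroboration (CuCl, KOtBu, (R)-DTBM-SEGPHOS, pinacolborane, toluene, 40 °C) gives the bis(pinacol boronate) F1. NaBO3·4H2O in THF/H2O oxidises it to (2S,6S)-2-methyl-6-[(1R)-4-methylcyclohex-3-en-1-yl]heptane-1,7-diol F2. Boc2O with Mg(ClO4)2 (10 mol%) in CH2Cl2 at 40 °C converts both primary alcohols into tert-butyl ethers, which is 6.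

**Step 5.** Adduct 11 may close through oxygen (pyranone or pyran) instead of carbon, the weakly acidic CH2OMe carbon may be slow in the aldol, and the trans/cis ratio at the CH(CH3) centre may be modest. The fallback reverses the polarity of the first C–C bond; it sets out from 8 (with 10) and returns at 12. Compound 10 is heated with HC(OEt)3 and Ac2O (130 °C) to give methyl 2-(ethoxymethylidene)-4-methoxy-3-oxobutanoate F3. Ketone 8 is converted with LiN(i-Pr)2 (THF, −78 °C) into the kinetic lithium enolate F4. Addition–elimination of F4 on F3 gives the same ene-dione 11 as its lithium salt. NaOMe in MeOH at 65 °C then closes it to 12; under these conditions O-cyclised products reopen and the arene is the thermodynamic sink.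

**Step 1.** The basic allyllithium may eliminate HBr from the homoallylic bromide (giving isoprene), and minor ring-metalated isomers may be alkylated. The fallback sets out from 1 (through 3, made as in step 1) and returns at 4. Allyllithium 3 is trapped with ethylene oxide (THF, −78 → 0 °C) to give 4-[(1R)-4-methylcyclohex-3-en-1-yl]pent-4-en-1-ol F5. TsCl/pyridine gives the tosylate F6. Coupling with CH2=C(CH3)MgBr and Li2CuCl4 (5 mol%) in THF at −20 → 0 °C gives 4.

## Further compounds

F1 | step 2 | 2,2'-[(2R,6S)-2-methyl-6-[(1R)-4-methylcyclohex-3-en-1-yl]heptane-1,7-diyl]bis(4,4,5,5-tetramethyl-1,3,2-dioxaborolane) | C[C@H](CB1OC(C)(C)C(C)(C)O1)CCC[C@H](CB2OC(C)(C)C(C)(C)O2)[C@@H]3CCC(C)=CC3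
F2 | step 2 | (2S,6S)-2-methyl-6-[(1R)-4-methylcyclohex-3-en-1-yl]heptane-1,7-diol | C[C@H](CO)CCC[C@H](CO)[C@@H]1CCC(C)=CC1
F3 | step 5 | methyl 2-(ethoxymethylidene)-4-methoxy-3-oxobutanoate (E/Z mixture) | CCOC=C(C(=O)OC)C(=O)COC
F4 | step 5 | lithium (3S,6R)-3-[(2S,6S)-1,7-di-tert-butoxy-6-methylheptan-2-yl]-6-methylcyclohex-1-en-1-olate | C[C@H](COC(C)(C)C)CCC[C@H](COC(C)(C)C)[C@@H]1CC[C@@H](C)C(O[Li])=C1
F5 | step 1 | 4-[(1R)-4-methylcyclohex-3-en-1-yl]pent-4-en-1-ol | OCCCC(=C)[C@@H]1CCC(C)=CC1
F6 | step 1 | 4-[(1R)-4-methylcyclohex-3-en-1-yl]pent-4-en-1-yl 4-methylbenzenesulfonate | Cc1ccc(cc1)S(=O)(=O)OCCCC(=C)[C@@H]1CCC(C)=CC1
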